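**Retrosynthetic overview**
- The aryl tiglate and the primary isovalerate are cut at their acyl C–O bonds. Until the oxirane exists, the phenol is carried as an allyl ether and the primary alcohol as a TBS ether, because a sulfur ylide would attack either ester.
- The strategy rests on the oxirane being terminal and 2,2-disubstituted: O1, the quaternary C2 (bearing the benzene ring and the CH2O arm) and the unsubstituted C3H2. C3 and its two ring bonds (C2–C3 and C3–O1) go back to a one-carbon sulfoxonium ylide and the aryl silyloxymethyl ketone whose carbonyl carbon is C2; a chiral LaLi3 tris(binaphthoxide) catalyst sets C2.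
- The ketone comes from an aryllithium (bromine–lithium exchange on ortho-brominated, O-allylated 4-methoxy-3-methylphenol) and the Weinreb amide of O-silylated glycolic acid.
- Ring order: the benzene ring is bought; the oxirane is the only ring made (step 7).

Key step: step 7

Assumption (sense of induction): the catalyst is taken to treat the CH2OSi arm as it treats the methyl group of an aryl methyl ketone. The oxirane needed then corresponds atom for atom (O, ring CH2 and aryl in the same places) to the 2-aryl-2-methyloxirane of R descriptor. The BINOL antipode that gives that series is the one meant and is written below as (R)-BINOL; if a test run shows the opposite sense, (S)-BINOL is used with no other change.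

**Step 1**
Reactants: 1 4-methoxy-3-methylphenol; 2 N-bromosuccinimide
Product: 3 2-bromo-4-methoxy-5-methylphenol
Conditions: i-Pr2NH (10 mol %), CH2Cl2, 0 °C
Reagents that add atoms: N-bromosuccinimide, O=C1CCC(=O)N1Br
Why: Electrophilic aromatic bromination; the hydroxyl is the strongest director, its para position is blocked by OMe, and of its two ortho carbons the one para to the methyl is the more activated and the less hindered.

**Step 2**
Reactants: 3 2-bromo-4-methoxy-5-methylphenol; 4 allyl bromide
Product: 5 1-(allyloxy)-2-bromo-4-methoxy-5-methylbenzene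
Conditions: K2CO3, DMF, rt
Reagents that add atoms: allyl bromide, C=CCBr
Why: Williamson ether synthesis of a phenoxide with an allylic bromide; the allyl ether should survive organolithium at low temperature, the ylide and fluoride, and is removable later under near-neutral conditions.

**Step 3**
Reactants: 6 methyl glycolate; 7 tert-butyldimethylsilyl chloride
Product: 8 methyl 2-[(tert-butyldimethylsilyl)oxy]acetate
Conditions: imidazole, DMF, rt
Reagents that add atoms: tert-butyldimethylsilyl chloride, CC(C)(C)[Si](C)(C)Cl
Why: Standard imidazole-promoted silylation of a primary alcohol.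

**Step 4**
Reactants: 8 methyl 2-[(tert-butyldimethylsilyl)oxy]acetate; 9 N,O-dimethylhydroxylamine hydrochloride
Product: 10 2-[(tert-butyldimethylsilyl)oxy]-N-methoxy-N-methylacetamide
Conditions: i-PrMgCl (3 equiv), THF, −20 → 0 °C
Reagents that add atoms: N,O-dimethylhydroxylamine hydrochloride, CNOC.Cl
Why: Direct Weinreb amide formation from an ester with the chloromagnesium amide made in the flask; the silyl ether is inert to the Grignard base at this temperature.

**Step 5**
Reactants: 5 1-(allyloxy)-2-bromo-4-methoxy-5-methylbenzene; 10 2-[(tert-butyldimethylsilyl)oxy]-N-methoxy-N-methylacetamide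
Product: 12 1-[2-(allyloxy)-5-methoxy-4-methylphenyl]-2-[(tert-butyldimethylsilyl)oxy]ethan-1-one, via [2-(allyloxy)-5-methoxy-4-methylphenyl]lithium 11 (not isolated)
Conditions: n-BuLi (1.05 equiv), THF, −78 °C; then 10, −78 → −40 °C; sat. aq. NH4Cl
Reagents that add atoms: 2-[(tert-butyldimethylsilyl)oxy]-N-methoxy-N-methylacetamide (10), CON(C)C(=O)CO[Si](C)(C)C(C)(C)C
Why: Bromine–lithium exchange at −78 °C should outrun any reaction of the aryllithium with its own allyl ether, and the Weinreb ketone synthesis stops at the chelated tetrahedral adduct, so the ketone is released only on quench.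

**Step 6**
Reactants: 13 trimethylsulfoxonium chloride
Product: 14 dimethyloxosulfonium methylide (filtered, titrated THF solution, used as such)
Conditions: NaH, THF, reflux; filtration under argon
Reagents that add atoms: none
Why: Deprotonation of the sulfoxonium salt by NaH (Corey's ylide preparation); the chloride gives a THF solution free of DMSO and alkoxide, which would compete for the lanthanum catalyst.

**Step 7**
Reactants: 12 1-[2-(allyloxy)-5-methoxy-4-methylphenyl]-2-[(tert-butyldimethylsilyl)oxy]ethan-1-one; 14 dimethyloxosulfonium methylide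
Product: 15 (2R)-2-[2-(allyloxy)-5-methoxy-4-methylphenyl]-2-{[(tert-butyldimethylsilyl)oxy]methyl}oxirane
Conditions: 14 (1.2 equiv), LaLi3[(R)-binaphthoxide]3 (10 mol %, from La(OiPr)3, (R)-BINOL, n-BuLi), (2,4,6-(MeO)3C6H2)3P=O (10 mol %), 5 Å MS, THF, rt
Reagents that add atoms: dimethyloxosulfonium methylide (14), C[S+](C)(=O)[CH2-]
Why: The ketone binds to trivalent lanthanum in the binaphthoxide framework while the ylide is held at a lithium binaphthoxide arm; the ylide carbon adds to one face of the C=O to give the betaine (new C2–C3 bond), and the alkoxide then expels dimethyl sulfoxide in a 3-exo-tet closure that forms the C3–O1 bond. The closest known reaction type is the catalytic asymmetric Corey–Chaykovsky epoxidation of aryl methyl ketones with this heterobimetallic catalyst and a triarylphosphine oxide; here CH2OSi stands where methyl stood, so the level of induction is an extrapolation. The new quaternary stereocenter is the former carbonyl carbon, and its configuration is fixed by the face of addition, which the binaphthoxide pocket chooses by telling the flat aryl group from the sp3 CH2OSi arm, possibly helped by a second contact of the α-oxygen. The step needs enantiofacial selectivity and chemoselectivity for 1,2-addition: the unactivated allyl ether alkene is no acceptor for a sulfoxonium ylide, no ester is present yet, and a small excess of ylide at room temperature should avoid a second methylene insertion to the oxetane.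

**Step 8**
Reactants: 15 (2R)-2-[2-(allyloxy)-5-methoxy-4-methylphenyl]-2-{[(tert-butyldimethylsilyl)oxy]methyl}oxirane
Product: 16 {(2S)-2-[2-(allyloxy)-5-methoxy-4-methylphenyl]oxiran-2-yl}methanol
Conditions: tetrabutylammonium fluoride (1.1 equiv), THF, 0 °C
Reagents that add atoms: none
Why: Fluoride desilylation leaves the base-stable oxirane and both aryl ethers alone; no bond at the stereocenter is touched, and the descriptor changes from R to S only because CH2OH ranks below the ring CH2 whereas CH2OSi ranked above it.

**Step 9**
Reactants: 16 {(2S)-2-[2-(allyloxy)-5-methoxy-4-methylphenyl]oxiran-2-yl}methanol; 17 isovaleryl chloride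
Product: 18 {(2R)-2-[2-(allyloxy)-5-methoxy-4-methylphenyl]oxiran-2-yl}methyl 3-methylbutanoate
Conditions: Et3N, DMAP (cat.), CH2Cl2, 0 °C
Reagents that add atoms: isovaleryl chloride, CC(C)CC(Cl)=O
Why: DMAP-catalysed acylation of a primary alcohol; the excess of amine keeps the medium basic, so the acid-labile benzylic oxirane should not open.

**Step 10**
Reactants: 18 {(2R)-2-[2-(allyloxy)-5-methoxy-4-methylphenyl]oxiran-2-yl}methyl 3-methylbutanoate
Product: 19 [(2R)-2-(2-hydroxy-5-methoxy-4-methylphenyl)oxiran-2-yl]methyl 3-methylbutanoate
Conditions: Pd(PPh3)4 (5 mol %), morpholine (3 equiv), THF, rt, degassed; pH 7 buffer wash, used at once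
Reagents that add atoms: none
Why: Tsuji–Trost-type deallylation, in which zerovalent palladium ionises the aryl allyl ether to a π-allyl complex and the phenoxide, and morpholine takes the allyl group; the weakly basic medium should spare the ester and the oxirane.

**Step 11**
Reactants: 19 [(2R)-2-(2-hydroxy-5-methoxy-4-methylphenyl)oxiran-2-yl]methyl 3-methylbutanoate; 20 tigloyl chloride, (2E)-2-methylbut-2-enoyl chloride
Product: 21 4-methoxy-5-methyl-2-[(2R)-2-{[(3-methylbutanoyl)oxy]methyl}oxiran-2-yl]phenyl (2E)-2-methylbut-2-enoate (CNP0108422.1)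
Conditions: Et3N, DMAP (cat.), CH2Cl2, −20 → 0 °C, acid chloride added last
Reagents that add atoms: tigloyl chloride, C/C=C(\C)C(Cl)=O
Why: DMAP-catalysed O-acylation of the phenol; the E alkene of the acid chloride is carried over unchanged, and low temperature with the chloride added last should keep deconjugation through the vinylketene down.

**Compound list**
1 | 4-methoxy-3-methylphenol | Cc1cc(O)ccc1OC | starting material
2 | N-bromosuccinimide | O=C1CCC(=O)N1Br | starting material
3 | 2-bromo-4-methoxy-5-methylphenol | Cc1cc(O)c(Br)cc1OC | intermediate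
4 | allyl bromide | C=CCBr | starting material
5 | 1-(allyloxy)-2-bromo-4-methoxy-5-methylbenzene | Cc1cc(OCC=C)c(Br)cc1OC | intermediate
6 | methyl glycolate | COC(=O)CO | starting material
7 | tert-butyldimethylsilyl chloride | CC(C)(C)[Si](C)(C)Cl | starting material
8 | methyl 2-[(tert-butyldimethylsilyl)oxy]acetate | COC(=O)CO[Si](C)(C)C(C)(C)C | intermediate
9 | N,O-dimethylhydroxylamine hydrochloride | CNOC.Cl | starting material
10 | 2-[(tert-butyldimethylsilyl)oxy]-N-methoxy-N-methylacetamide | CON(C)C(=O)CO[Si](C)(C)C(C)(C)C | intermediate
11 | [2-(allyloxy)-5-methoxy-4-methylphenyl]lithium | [Li]c1cc(OC)c(C)cc1OCC=C | intermediate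
12 | 1-[2-(allyloxy)-5-methoxy-4-methylphenyl]-2-[(tert-butyldimethylsilyl)oxy]ethan-1-one | Cc1cc(OCC=C)c(cc1OC)C(=O)CO[Si](C)(C)C(C)(C)C | intermediate
13 | trimethylsulfoxonium chloride | C[S+](C)(C)=O.[Cl-] | starting material
14 | dimethyloxosulfonium methylide | C[S+](C)(=O)[CH2-] | intermediate
15 | (2R)-2-[2-(allyloxy)-5-methoxy-4-methylphenyl]-2-{[(tert-butyldimethylsilyl)oxy]methyl}oxirane | Cc1cc(OCC=C)c(cc1OC)[C@]1(CO[Si](C)(C)C(C)(C)C)CO1 | intermediate
16 | {(2S)-2-[2-(allyloxy)-5-methoxy-4-methylphenyl]oxiran-2-yl}methanol | Cc1cc(OCC=C)c(cc1OC)[C@]1(CO)CO1 | intermediate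
17 | isovaleryl chloride | CC(C)CC(Cl)=O | starting material
18 | {(2R)-2-[2-(allyloxy)-5-methoxy-4-methylphenyl]oxiran-2-yl}methyl 3-methylbutanoate | Cc1cc(OCC=C)c(cc1OC)[C@]1(COC(=O)CC(C)C)CO1 | intermediate
19 | [(2R)-2-(2-hydroxy-5-methoxy-4-methylphenyl)oxiran-2-yl]methyl 3-methylbutanoate | Cc1cc(O)c(cc1OC)[C@]1(COC(=O)CC(C)C)CO1 | intermediate
20 | tigloyl chloride, (2E)-2-methylbut-2-enoyl chloride | C/C=C(\C)C(Cl)=O | starting material
21 | 4-methoxy-5-methyl-2-[(2R)-2-{[(3-methylbutanoyl)oxy]methyl}oxiran-2-yl]phenyl (2E)-2-methylbut-2-enoate | C/C=C(\C)C(=O)Oc1cc(C)c(OC)cc1[C@]1(COC(=O)CC(C)C)CO1 | target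

**Step count**
Total steps: 11. Longest linear sequence: 8 steps (1, 2, 5, 7, 8, 9, 10, 11).

**Steps most likely to fail**

1. Step 7. Facial selectivity may be poor, because the CH2OSi arm is larger than the methyl group the catalyst pocket is known to handle. An uncatalysed, racemic addition to the more electrophilic α-oxygenated ketone may also compete, as may enolisation of the ketone by the ylide. The fallback sets out from ketone 12 and comes back at epoxy alcohol 16.
   - Wittig methylenation (Ph3PCH3Br, KOt-Bu, THF, 0 °C) should give tert-butyl({2-[2-(allyloxy)-5-methoxy-4-methylphenyl]prop-2-en-1-yl}oxy)dimethylsilane F1.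
   - Tetrabutylammonium fluoride in THF should free the allylic alcohol 2-[2-(allyloxy)-5-methoxy-4-methylphenyl]prop-2-en-1-ol F2.
   - Sharpless asymmetric epoxidation (Ti(OiPr)4, diisopropyl L-(+)-tartrate, t-BuOOH, 4 Å MS, CH2Cl2, −20 °C) should then give 16.
   - The L-(+)-tartrate is chosen because it is the antipode that turns allyl alcohol into (S)-glycidol; here the aryl group takes the place of H as the lowest-ranked substituent.
   - The allyl ether alkene has no directing hydroxyl and should stay untouched.

2. Step 10. The oxirane may be lost once the ortho-phenol is free: the phenol or phenoxide can push out the benzylic C–O bond (ortho-quinone methide formation), and morpholine may open the ring during the reaction or work-up. The fallback sets out from 18 and comes back at target 21 without a free phenol.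
   - Hydrostannolysis (Pd(PPh3)4 cat., Bu3SnH 1.05 equiv, CH2Cl2, rt) should cleave the allyl ether to propene and the tin phenoxide {(2R)-2-[5-methoxy-4-methyl-2-(tributylstannyloxy)phenyl]oxiran-2-yl}methyl 3-methylbutanoate F3.
   - Once the hydride is consumed, tigloyl chloride is added to the same flask at 0 °C and should acylate F3 to 21.
   - No amine base and no free phenoxide are present at any point.

3. Step 5. The ortho-allyloxy aryllithium may undergo anionic side reactions (5-exo carbolithiation onto the allyl group or Wittig rearrangement if the mixture warms), or may deprotonate the Weinreb amide instead of adding to it. The fallback sets out from phenol 1, uses no organolithium, and comes back at ketone 12.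
   - Acetylation (Ac2O, pyridine) should give 4-methoxy-3-methylphenyl acetate F4.
   - Fries rearrangement (BF3·OEt2, 110 °C) should move the acetyl group to the ring carbon ortho to oxygen and para to methyl, giving 1-(2-hydroxy-5-methoxy-4-methylphenyl)ethan-1-one F5.
   - O-Allylation (allyl bromide, K2CO3, DMF, 60 °C) should give 1-[2-(allyloxy)-5-methoxy-4-methylphenyl]ethan-1-one F6.
   - Enol silylation (LiN(SiMe3)2, Me3SiCl, THF, −78 °C) should give ({1-[2-(allyloxy)-5-methoxy-4-methylphenyl]ethenyl}oxy)trimethylsilane F7.
   - Rubottom oxidation (mCPBA, NaHCO3, CH2Cl2, 0 °C; aqueous citric acid) should give 1-[2-(allyloxy)-5-methoxy-4-methylphenyl]-2-hydroxyethan-1-one F8; the electron-rich enol ether should react well before the allyl alkene.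
   - Silylation (tert-butyldimethylsilyl chloride, imidazole, DMF) should then give 12.

**Further compounds**
F1 | step 7 | tert-butyl({2-[2-(allyloxy)-5-methoxy-4-methylphenyl]prop-2-en-1-yl}oxy)dimethylsilane | Cc1cc(OCC=C)c(cc1OC)C(=C)CO[Si](C)(C)C(C)(C)C
F2 | step 7 | 2-[2-(allyloxy)-5-methoxy-4-methylphenyl]prop-2-en-1-ol | Cc1cc(OCC=C)c(cc1OC)C(=C)CO
F3 | step 10 | {(2R)-2-[5-methoxy-4-methyl-2-(tributylstannyloxy)phenyl]oxiran-2-yl}methyl 3-methylbutanoate | CCCC[Sn](CCCC)(CCCC)Oc1cc(C)c(OC)cc1[C@]1(COC(=O)CC(C)C)CO1
F4 | step 5 | 4-methoxy-3-methylphenyl acetate | CC(=O)Oc1ccc(OC)c(C)c1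
F5 | step 5 | 1-(2-hydroxy-5-methoxy-4-methylphenyl)ethan-1-one | CC(=O)c1cc(OC)c(C)cc1O
F6 | step 5 | 1-[2-(allyloxy)-5-methoxy-4-methylphenyl]ethan-1-one | CC(=O)c1cc(OC)c(C)cc1OCC=C
F7 | step 5 | ({1-[2-(allyloxy)-5-methoxy-4-methylphenyl]ethenyl}oxy)trimethylsilane | C=C(O[Si](C)(C)C)c1cc(OC)c(C)cc1OCC=C
F8 | step 5 | 1-[2-(allyloxy)-5-methoxy-4-methylphenyl]-2-hydroxyethan-1-one | OCC(=O)c1cc(OC)c(C)cc1OCC=C
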